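**Retrosynthetic overview**

1. Komaroviquinone 22 ⇐ CAN oxidation of trimethoxyarene hemiketal 21 ⇐ C7 benzylic oxidation of tertiary alcohol 19 ⇐ hydrogenation and C7–O hydrogenolysis of bridged ether 18.
2. 18 ⇐ one cationic cascade from isochroman ketal 15: Prins attack of the C7 prenyl group on the C10 oxocarbenium ion (C5–C10 bond; oxolane ring and seven-membered ring B together, as an 8-oxabicyclo[3.2.1]octane), then closure of ring A by the C3–C4 bond between the resulting tertiary C4 cation and a Z vinylsilane.
3. Enabling feature: the C7–O–C10 bridge makes C7 and C10 the bridgeheads of an 8-oxabicyclo[3.2.1]octane whose two-carbon bridge C5–C6 carries the gem-dimethyl carbon C4 on C5. A 3-methylbut-2-enyl group on C7 therefore delivers C5 to C10 and leaves a cation at C4 within reach of C3; the single preset stereocenter C7 fixes C10 through the bridge and C5 through a reversible Prins step (both ketal epimers and both C5 epimers funnel to one product).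
4. 15 ⇐ lactone 12 + silylpropargyl Grignard reagent; 12 ⇐ aryl iodide 10 + Reformatsky reagent; 10 ⇐ Brown allylation and cross-metathesis of aldehyde 7 ⇐ 1,2,4-trimethoxybenzene 1. The C7–O bond serves at the alcohol level as a stereocontrolling tether, is cut in step 11 and re-formed at the ketone level in step 12.
5. Ring order: ring C (from 1) → pyran ring (lactone 12) → oxolane ring, ring B and ring A (key step) → hemiketal → quinone.

Key step: step 10

Remark: carbons carry icetexane numbers (ring A: C1–C5 and C10; ring B: C5, C6, C7, C8, C9, C20, C10; ring C: C8, C9, C11–C14), and the formylation of 4 is assumed to follow the regiochemistry of 1,2,4-trimethoxybenzene itself.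

**Route**

Step 1
Reactants: 1 1,2,4-trimethoxybenzene
Product: 3 2-(2,3,6-trimethoxyphenyl)propan-2-ol, via aryllithium 2 (not isolated)
Conditions: n-BuLi, TMEDA, THF, 0 °C; then acetone, −78 °C to rt
Reagents that add atoms: acetone CC(C)=O
Why: Directed ortho-metalation takes the ring proton between two methoxy groups, and the aryllithium adds to the carbonyl group of acetone.

Step 2
Reactants: 3 2-(2,3,6-trimethoxyphenyl)propan-2-ol
Product: 4 1,2,4-trimethoxy-3-(propan-2-yl)benzene
Conditions: Et3SiH, CF3CO2H, CH2Cl2, 0 °C to rt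
Reagents that add atoms: none
Why: Ionic hydrogenation, in which the tertiary benzylic alcohol ionizes in CF3CO2H and the cation takes hydride from Et3SiH.

Step 3
Reactants: 4 1,2,4-trimethoxy-3-(propan-2-yl)benzene
Product: 6 2,4,5-trimethoxy-3-(propan-2-yl)benzaldehyde, via α-chloro ether 5 (not isolated)
Conditions: Cl2CHOMe, TiCl4, CH2Cl2, −20 to 0 °C; then H2O
Reagents that add atoms: dichloromethyl methyl ether COC(Cl)Cl; water O
Why: Rieche formylation (electrophilic aromatic substitution) should go ortho to the 4-methoxy and para to the 2-methoxy group, the position attacked in 1,2,4-trimethoxybenzene itself, and water hydrolyses the α-chloro ether.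

Step 4
Reactants: 6 2,4,5-trimethoxy-3-(propan-2-yl)benzaldehyde
Product: 7 2-iodo-3,4,6-trimethoxy-5-(propan-2-yl)benzaldehyde
Conditions: N-iodosuccinimide, CF3CO2H (cat.), MeCN, rt
Reagents that add atoms: N-iodosuccinimide O=C1CCC(=O)N1I
Why: Electrophilic aromatic iodination at the only ring hydrogen left, which lies ortho to a methoxy group.

Step 5
Reactants: 7 2-iodo-3,4,6-trimethoxy-5-(propan-2-yl)benzaldehyde
Product: 9 (1S)-1-[2-iodo-3,4,6-trimethoxy-5-(propan-2-yl)phenyl]but-3-en-1-ol, via borinate ester 8 (not isolated)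
Conditions: (−)-Ipc2B(allyl) (from (+)-α-pinene), Et2O, −78 °C; then NaOH, H2O2, 0 °C to rt
Reagents that add atoms: (−)-B-allyldiisopinocampheylborane C=CCB([C@@H]1C[C@@H]2C[C@H]([C@H]1C)C2(C)C)[C@@H]1C[C@@H]2C[C@H]([C@H]1C)C2(C)C
Why: Brown allylation through a six-membered chair transition state under reagent control, the borane from (+)-α-pinene giving the S carbinol as it does with benzaldehyde, which sets the future C7.

Step 6
Reactants: 9 (1S)-1-[2-iodo-3,4,6-trimethoxy-5-(propan-2-yl)phenyl]but-3-en-1-ol
Product: 10 (1S)-1-[2-iodo-3,4,6-trimethoxy-5-(propan-2-yl)phenyl]-4-methylpent-3-en-1-ol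
Conditions: 2-methylbut-2-ene (excess), second-generation Grubbs catalyst RuCl2(PCy3)(H2IMes)(=CHPh) (cat.), CH2Cl2, 40 °C
Reagents that add atoms: 2-methylbut-2-ene CC=C(C)C
Why: Olefin cross-metathesis with an excess of 2-methylbut-2-ene turns the terminal alkene into the trisubstituted prenyl alkene and tolerates the alcohol and the aryl iodide.

Step 7
Reactants: 10 (1S)-1-[2-iodo-3,4,6-trimethoxy-5-(propan-2-yl)phenyl]-4-methylpent-3-en-1-ol
Product: 12 (1S)-5,6,8-trimethoxy-1-(3-methylbut-2-en-1-yl)-7-(propan-2-yl)-1,4-dihydro-3H-2-benzopyran-3-one, via hydroxy ester 11 (not isolated)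
Conditions: BrZnCH2CO2Et (THF solution, excess), Pd(dba)2 (cat.), P(t-Bu)3 (cat.), THF, rt; then PPTS (cat.), toluene, 50 °C
Reagents that add atoms: (2-ethoxy-2-oxoethyl)zinc bromide CCOC(=O)C[Zn]Br
Why: Negishi coupling of the Reformatsky reagent (palladium-catalysed α-arylation of a zinc ester enolate) followed by acid-catalysed lactonization to the six-membered lactone, with C7 untouched.

Step 8
Reactants: 12 (1S)-5,6,8-trimethoxy-1-(3-methylbut-2-en-1-yl)-7-(propan-2-yl)-1,4-dihydro-3H-2-benzopyran-3-one
Product: 14 (1S)-3,5,6,8-tetramethoxy-1-(3-methylbut-2-en-1-yl)-7-(propan-2-yl)-3-[3-(trimethylsilyl)prop-2-yn-1-yl]-3,4-dihydro-1H-2-benzopyran (C3 epimers), via lactol 13 (not isolated)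
Conditions: Me3SiC≡CCH2Br, Mg, Et2O; then 12, THF, −78 °C; then MeOH, PPTS (cat.), 0 °C
Reagents that add atoms: [3-(trimethylsilyl)prop-2-yn-1-yl]magnesium bromide C[Si](C)(C)C#CC[Mg]Br; methanol CO
Why: Grignard addition to a lactone that stops at the lactol at low temperature, as in C-glycoside synthesis, with the silyl group directing the propargyl-allenyl reagent to the propargyl product, followed by acid-catalysed exchange of the lactol hydroxyl for methoxy; the new ketal center is a mixture that step 10 erases.

Step 9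
Reactants: 14 (1S)-3,5,6,8-tetramethoxy-1-(3-methylbut-2-en-1-yl)-7-(propan-2-yl)-3-[3-(trimethylsilyl)prop-2-yn-1-yl]-3,4-dihydro-1H-2-benzopyran
Product: 15 (1S)-3,5,6,8-tetramethoxy-1-(3-methylbut-2-en-1-yl)-7-(propan-2-yl)-3-[(2Z)-3-(trimethylsilyl)prop-2-en-1-yl]-3,4-dihydro-1H-2-benzopyran (C3 epimers)
Conditions: H2 (1 atm), Pd/CaCO3 poisoned with Pb(OAc)2 (Lindlar catalyst), quinoline, EtOAc, rt
Reagents that add atoms: none
Why: Lindlar semi-hydrogenation adds H2 syn to the silylalkyne and so gives the Z vinylsilane, while the trisubstituted prenyl alkene is not reduced.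

Step 10
Reactants: 15 (1S)-3,5,6,8-tetramethoxy-1-(3-methylbut-2-en-1-yl)-7-(propan-2-yl)-3-[(2Z)-3-(trimethylsilyl)prop-2-en-1-yl]-3,4-dihydro-1H-2-benzopyran
Product: 18 (5S,7S,10S)-7,10-epoxy-11,12,14-trimethoxyicetexa-2,8,11,13-tetraene, via oxocarbenium ion 16 (not isolated), via tertiary carbocation 17 (not isolated)
Conditions: TMSOTf (cat.), 2,6-di-tert-butyl-4-methylpyridine (cat.), CH2Cl2, −78 to −30 °C
Reagents that add atoms: none
Why: Proposed new method: TMSOTf removes the ketal methoxy group as MeOSiMe3 and both ketal epimers give the same cyclic oxocarbenium ion 16, whose C10 is attacked by C5 of the prenyl group on C7 (Prins cyclization) to give the tertiary C4 cation 17, which is captured at the silicon-bearing C3 of the Z vinylsilane (β-silyl cation, then loss of Me3Si+ that regenerates TMSOTf) to leave the C2=C3 alkene. The closest known reaction types are the Prins (oxonium-ene) cyclization of oxocarbenium ions bearing a 3-methylbut-2-enyl group, which gives oxolanes with an exocyclic tertiary cation, bridging Prins cyclizations of cyclic oxocarbenium ions to 8-oxabicyclo[3.2.1]octanes, and vinylsilane-terminated cation cyclizations; their union in one cascade on an isochroman ketal is the new element. The oxolane ring (O, C7, C6, C5, C10) closes 5-exo with respect to the prenyl double bond and thereby also closes the seven-membered ring B as the second ring of the bicycle, and ring A closes 6-endo at the vinylsilane by the C3–C4 bond. C10 is set by C7, because the two-carbon tether can reach the oxocarbenium carbon only on the face syn to C6, and C5 is set by ring strain, because only the C5 epimer of 17 whose cation lies cis to C1 on the oxolane ring can close a cis-fused ring A, while the other epimer returns to 16 by fragmentation (retro-Prins) and is funnelled through. The step needs attack by C5 and not C4 of the prenyl group (tertiary against secondary cation), attack at C3 and not C2 of the vinylsilane (β-silicon effect and six- against five-membered ring), and capture of the cation ahead of proton loss (the Z geometry places silicon for the endocyclic mode, and proton loss is reversible under the acidic conditions). The hexasubstituted arene has no free position for a Friedel-Crafts side reaction.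

Step 11
Reactants: 18 (5S,7S,10S)-7,10-epoxy-11,12,14-trimethoxyicetexa-2,8,11,13-tetraene
Product: 19 (5S,10S)-11,12,14-trimethoxyicetexa-8,11,13-trien-10-ol
Conditions: H2 (3 atm), Pd(OH)2/C, EtOAc–AcOH, rt
Reagents that add atoms: none
Why: Catalytic hydrogenation saturates the C2=C3 alkene and hydrogenolysis cleaves the benzylic C7–O bond in the same operation, leaving the C10–O bond and thus the configuration of the tertiary alcohol untouched.

Step 12
Reactants: 19 (5S,10S)-11,12,14-trimethoxyicetexa-8,11,13-trien-10-ol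
Product: 21 (5S,7S,10S)-7,10-epoxy-11,12,14-trimethoxyicetexa-8,11,13-trien-7-ol, via hydroxy ketone 20 (not isolated)
Conditions: t-BuOOH (aq.), Rh2(cap)4 (cat., cap = caprolactamate), NaHCO3, ClCH2CH2Cl, 40 °C
Reagents that add atoms: tert-butyl hydroperoxide CC(C)(C)OO
Why: Benzylic oxidation by hydrogen abstraction with tert-butylperoxyl radicals (dirhodium caprolactamate catalysis) should take the open C7 methylene in preference to the neopentyl-type C20 methylene and the twisted isopropyl methine, and the C10 hydroxyl adds to the new ketone to give the bridged hemiketal, whose C7 configuration is the only one the bridge allows.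

Step 13
Reactants: 21 (5S,7S,10S)-7,10-epoxy-11,12,14-trimethoxyicetexa-8,11,13-trien-7-ol
Product: 22 komaroviquinone
Conditions: (NH4)2Ce(NO3)6, MeCN–H2O, 0 °C
Reagents that add atoms: water O
Why: Oxidative demethylation of the para-dimethoxyarene by tetravalent cerium (CAN oxidation) gives the para-quinone with the carbonyl oxygens from water, the C12 methoxy group and the hemiketal staying in place.

**Compound list**

1 | 1,2,4-trimethoxybenzene | COc1ccc(OC)c(OC)c1 | starting material
2 | (2,3,6-trimethoxyphenyl)lithium (not isolated) | COc1c([Li])c(OC)ccc1OC | intermediate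
3 | 2-(2,3,6-trimethoxyphenyl)propan-2-ol | COc1c(C(C)(C)O)c(OC)ccc1OC | intermediate
4 | 1,2,4-trimethoxy-3-(propan-2-yl)benzene | COc1c(C(C)C)c(OC)ccc1OC | intermediate
5 | 1-[chloro(methoxy)methyl]-2,4,5-trimethoxy-3-(propan-2-yl)benzene (α-chloro ether, not isolated) | COc1c(C(C)C)c(OC)c(C(Cl)OC)cc1OC | intermediate
6 | 2,4,5-trimethoxy-3-(propan-2-yl)benzaldehyde | COc1c(C(C)C)c(OC)c(C=O)cc1OC | intermediate
7 | 2-iodo-3,4,6-trimethoxy-5-(propan-2-yl)benzaldehyde | COc1c(C(C)C)c(OC)c(C=O)c(I)c1OC | intermediate
8 | diisopinocampheylborinate ester of alcohol 9 (not isolated) | COc1c(C(C)C)c(OC)c([C@@H](OB([C@@H]2C[C@@H]3C[C@H]([C@H]2C)C3(C)C)[C@@H]2C[C@@H]3C[C@H]([C@H]2C)C3(C)C)CC=C)c(I)c1OC | intermediate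
9 | (1S)-1-[2-iodo-3,4,6-trimethoxy-5-(propan-2-yl)phenyl]but-3-en-1-ol | COc1c(C(C)C)c(OC)c([C@@H](O)CC=C)c(I)c1OC | intermediate
10 | (1S)-1-[2-iodo-3,4,6-trimethoxy-5-(propan-2-yl)phenyl]-4-methylpent-3-en-1-ol | COc1c(C(C)C)c(OC)c([C@@H](O)CC=C(C)C)c(I)c1OC | intermediate
11 | ethyl {2-[(1S)-1-hydroxy-4-methylpent-3-en-1-yl]-3,5,6-trimethoxy-4-(propan-2-yl)phenyl}acetate (not isolated) | COc1c(C(C)C)c(OC)c([C@@H](O)CC=C(C)C)c(CC(=O)OCC)c1OC | intermediate
12 | (1S)-5,6,8-trimethoxy-1-(3-methylbut-2-en-1-yl)-7-(propan-2-yl)-1,4-dihydro-3H-2-benzopyran-3-one | COc1c(C(C)C)c(OC)c2c(c1OC)CC(=O)O[C@H]2CC=C(C)C | intermediate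
13 | (1S)-5,6,8-trimethoxy-1-(3-methylbut-2-en-1-yl)-7-(propan-2-yl)-3-[3-(trimethylsilyl)prop-2-yn-1-yl]-3,4-dihydro-1H-2-benzopyran-3-ol (lactol, C3 epimers, not isolated) | COc1c(C(C)C)c(OC)c2c(c1OC)CC(O)(CC#C[Si](C)(C)C)O[C@H]2CC=C(C)C | intermediate
14 | (1S)-3,5,6,8-tetramethoxy-1-(3-methylbut-2-en-1-yl)-7-(propan-2-yl)-3-[3-(trimethylsilyl)prop-2-yn-1-yl]-3,4-dihydro-1H-2-benzopyran (C3 epimers) | COc1c(C(C)C)c(OC)c2c(c1OC)CC(OC)(CC#C[Si](C)(C)C)O[C@H]2CC=C(C)C | intermediate
15 | (1S)-3,5,6,8-tetramethoxy-1-(3-methylbut-2-en-1-yl)-7-(propan-2-yl)-3-[(2Z)-3-(trimethylsilyl)prop-2-en-1-yl]-3,4-dihydro-1H-2-benzopyran (C3 epimers) | COc1c(C(C)C)c(OC)c2c(c1OC)CC(OC)(C/C=C\[Si](C)(C)C)O[C@H]2CC=C(C)C | intermediate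
16 | cyclic oxocarbenium ion at C10 formed from 15 by loss of methoxide (not isolated) | COc1c(C(C)C)c(OC)c2c(c1OC)CC(C/C=C\[Si](C)(C)C)=[O+][C@H]2CC=C(C)C | intermediate
17 | tertiary carbocation at C4 of the 7,10-epoxy bicycle, with the Z vinylsilane chain on C10 (not isolated) | COc1c(C(C)C)c(OC)c2c(c1OC)C[C@]1(C/C=C\[Si](C)(C)C)O[C@H]2C[C@H]1[C+](C)C | intermediate
18 | (5S,7S,10S)-7,10-epoxy-11,12,14-trimethoxyicetexa-2,8,11,13-tetraene (bridged ether, H on C7) | COc1c(C(C)C)c(OC)c2c(c1OC)C[C@@]13CC=CC(C)(C)[C@@H]1C[C@@H]2O3 | intermediate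
19 | (5S,10S)-11,12,14-trimethoxyicetexa-8,11,13-trien-10-ol | COc1c(C(C)C)c(OC)c2c(c1OC)C[C@@]1(O)CCCC(C)(C)[C@@H]1CC2 | intermediate
20 | (5S,10S)-10-hydroxy-11,12,14-trimethoxyicetexa-8,11,13-trien-7-one (open form, not isolated) | COc1c(C(C)C)c(OC)c2c(c1OC)C[C@@]1(O)CCCC(C)(C)[C@@H]1CC2=O | intermediate
21 | (5S,7S,10S)-7,10-epoxy-11,12,14-trimethoxyicetexa-8,11,13-trien-7-ol (bridged hemiketal) | COc1c(C(C)C)c(OC)c2c(c1OC)C[C@@]13CCCC(C)(C)[C@@H]1C[C@]2(O)O3 | intermediate
22 | komaroviquinone, (5S,7S,10S) | COC1=C(C(C)C)C(=O)C2=C(C[C@@]34CCCC(C)(C)[C@@H]3C[C@]2(O)O4)C1=O | target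

**Step count and risks**

Total step count: 13. Longest linear sequence: 13 steps (1 to 22).

Steps most likely to fail:

Step 10 (bears the label "Proposed new method:"). Loss of a proton from cation 17 to an isopropenyl group, or protodesilylation of the vinylsilane, may outrun ring closure. A 1,2-hydride shift from C5 to C4 followed by ring contraction may drain the cation, and ionization of the benzylic C7–O bond would erode the C7 stereocenter. The fallback runs the two events apart with known reactions and sets out from 14. An In(OTf)3-catalysed Prins cyclization in the oxonium-ene mode, in which the silylalkyne cannot take part, should give the bridged ether with an isopropenyl group on C5, isopropenyl ether F1 (C5 epimers). Lindlar semi-hydrogenation should give the Z vinylsilane F2. Treatment of F2 with CF3SO3H in CH2Cl2 at low temperature is an alkene-initiated, vinylsilane-terminated cation-olefin cyclization: Markovnikov protonation regenerates cation 17, the unproductive C5 epimer re-enters through retro-Prins fragmentation, and the sequence comes back to the route at 18.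

Step 12. Hydrogen abstraction at C20 or at the isopropyl methine, oxidation of the electron-rich ring, or capture of a C7-oxidised intermediate by the C10 hydroxyl (which re-forms the bridged ether at the wrong oxidation level) may take over. The fallback sets out from 19. The tertiary alcohol is masked as its triethylsilyl ether F3 (TESOTf, 2,6-lutidine, CH2Cl2). The C7 methylene is oxidised with CrO3 and 3,5-dimethylpyrazole, the classical benzylic oxidation by hexavalent chromium used for C7 of aromatic abietanes, to the silyl ether ketone F4. Bu4NF in THF then frees the hydroxyl, whereupon hydroxy ketone 20 closes and the sequence comes back at 21.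

Step 7. Oxidative addition and transmetalation at an iodide flanked by two ortho substituents may be slow, and insertion of the arylpalladium intermediate into the prenyl alkene (intramolecular Heck reaction) may compete. The fallback sets out from 7 and introduces the acetic ester before any alkene is present. Migita–Stille coupling with Bu3SnCH2CO2Et (PdCl2(P(o-tol)3)2, ZnBr2, DMF, 80 °C) should give aldehyde ester F5. Brown allylation of F5 with the same borane should give hydroxy ester F6, which lactonizes under PPTS to allyl lactone F7. Cross-metathesis of F7 with 2-methylbut-2-ene under the conditions of step 6 comes back at 12.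

**Further compounds**

F1 | step 10 | 8-oxabicyclo[3.2.1]octane from 14 with H on C7, an isopropenyl group on C5 (C5 epimers) and a 3-(trimethylsilyl)prop-2-yn-1-yl group on C10 | COc1c(C(C)C)c(OC)c2c(c1OC)C[C@]1(CC#C[Si](C)(C)C)O[C@H]2CC1C(C)=C
F2 | step 10 | the same bridged ether with a (2Z)-3-(trimethylsilyl)prop-2-en-1-yl group on C10 (C5 epimers) | COc1c(C(C)C)c(OC)c2c(c1OC)C[C@]1(C/C=C\[Si](C)(C)C)O[C@H]2CC1C(C)=C
F3 | step 12 | (5S,10S)-11,12,14-trimethoxy-10-(triethylsilyloxy)icetexa-8,11,13-triene | COc1c(C(C)C)c(OC)c2c(c1OC)C[C@@]1(O[Si](CC)(CC)CC)CCCC(C)(C)[C@@H]1CC2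
F4 | step 12 | (5S,10S)-11,12,14-trimethoxy-10-(triethylsilyloxy)icetexa-8,11,13-trien-7-one | COc1c(C(C)C)c(OC)c2c(c1OC)C[C@@]1(O[Si](CC)(CC)CC)CCCC(C)(C)[C@@H]1CC2=O
F5 | step 7 | ethyl [2-formyl-3,5,6-trimethoxy-4-(propan-2-yl)phenyl]acetate | COc1c(C(C)C)c(OC)c(C=O)c(CC(=O)OCC)c1OC
F6 | step 7 | ethyl {2-[(1S)-1-hydroxybut-3-en-1-yl]-3,5,6-trimethoxy-4-(propan-2-yl)phenyl}acetate | COc1c(C(C)C)c(OC)c([C@@H](O)CC=C)c(CC(=O)OCC)c1OC
F7 | step 7 | (1S)-5,6,8-trimethoxy-1-(prop-2-en-1-yl)-7-(propan-2-yl)-1,4-dihydro-3H-2-benzopyran-3-one | COc1c(C(C)C)c(OC)c2c(c1OC)CC(=O)O[C@H]2CC=C
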